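**Plan**

1. Cuts: C12–C13 (Negishi coupling of butenolide vinyl iodide 41 with decalin iodide 43); ring A at C1–C10 and C2–C3 (acrolein supplies C1–C2, and its formyl group is a removable activator); ring B at C5–C10 (carbonyl-ene); C9–C11 and the C8/C9 pattern go back to a δ-lactone made from prenal.
2. Forward ring order: δ-lactone 5 → 11 (C6, C8, C9 set) → ring B (step 10) → temporary trans-fused 18→6 γ-lactone (step 14) → ring A (step 18) → lactone opened, side chain joined (step 30).
3. Enabling feature: in ring A the carbinol carbon C3 (next to quaternary C4) and the methyl-bearing quaternary C10 are 1,4-related through C4–C5. An exocyclic C10=CH2 on ring B and a non-enolisable C3 aldehyde on C4 can therefore be bridged by a two-carbon acceptor: H-atom transfer creates the C10 methyl and radical, conjugate addition makes C1–C10, and the resulting enolate closes C2–C3.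
4. Helpers: the γ-lactone ring (fixes C4, masks O6 and C18; reduced in step 21), the C2 formyl group (excised in step 20), the C12 benzyl ether.
5. Stereochemistry: C6 by catalyst (step 2); C8 and C9 by the lactone ring (steps 3, 6); C5 by a chair ene transition state; C4 by enolate alkylation anti to C10; C10 and C3 in the key step; C16 by D-proline; the E alkene by syn-hydrozirconation.

Key step: step 18

Remark: decalin atoms are numbered as in labdanes (ring A = C1–C5 + C10, ring B = C5–C10; C11/C12 = the CH2CH2 on C9; C18 = the CH2OH carbon on C4; C16 = butenolide carbinol carbon); β is the face of the C10 methyl, α the face of H5.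
Remark: (S)-Tol-BINAP is assumed to give the 6S lactone in step 2; if the sense of induction is the opposite, (R)-Tol-BINAP is used.
Remark: C4 in 17–21 and C2 in 26/27 are stereo-indeterminate centres that are erased in steps 16 and 20.

**Step 1**
Reactants: 1 methyl 3-methylbut-2-enoate
Product: 3 1-methoxy-3-methyl-1-(trimethylsilyloxy)buta-1,3-diene, via lithium dienolate 2 (not isolated)
Conditions: LiN(i-Pr)2, THF, −78 °C; then TMSCl
Reagents that add atoms: chlorotrimethylsilane, C[Si](C)(C)Cl
Why: Kinetic γ-deprotonation of the senecioate and O-silylation should give the silyl dienolate (silyl ketene acetal formation).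

**Step 2**
Reactants: 3 1-methoxy-3-methyl-1-(trimethylsilyloxy)buta-1,3-diene; 4 3-methylbut-2-enal
Product: 5 (S)-4-methyl-6-(2-methylprop-1-enyl)-5,6-dihydro-2H-pyran-2-one
Conditions: Cu(OTf)2 (10 mol%), (S)-Tol-BINAP (11 mol%), Bu4N[Ph3SiF2] (20 mol%), THF, −78 °C to rt
Reagents that add atoms: none
Why: Catalytic asymmetric vinylogous Mukaiyama aldol addition of the γ-carbon of 3 to the aldehyde, followed by lactonisation, should give the unsaturated δ-lactone; the chiral copper–bisphosphine catalyst sets C6 as S.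

**Step 3**
Reactants: 5 (S)-4-methyl-6-(2-methylprop-1-enyl)-5,6-dihydro-2H-pyran-2-one
Product: 6 3,4-epoxide of 5 with the epoxide oxygen trans to the C6 side chain
Conditions: 30% H2O2, NaOH (cat.), MeOH, 0 °C; then 1 M HCl
Reagents that add atoms: hydrogen peroxide, OO
Why: Nucleophilic (Weitz–Scheffer) epoxidation: hydroperoxide adds axially to C8 of the half-chair lactone trans to the pseudo-equatorial C6 side chain, so the epoxide oxygen (the future 8α-OH) ends up trans to that chain.

**Step 4**
Reactants: 6 epoxy lactone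
Product: 7 4-hydroxy-4-methyl-6-(2-methylprop-1-enyl)tetrahydropyran-2-one (4-OH trans and 4-CH3 cis to the C6 side chain)
Conditions: SmI2 (2.5 equiv), THF/MeOH, −78 °C
Reagents that add atoms: none
Why: SmI2 reductive cleavage of the Cα–O bond of the α,β-epoxy lactone should give the β-hydroxy lactone with the C8 carbinol centre untouched.

**Step 5**
Reactants: 8 2-(benzyloxy)ethanol
Product: 9 2-(benzyloxy)ethyl trifluoromethanesulfonate
Conditions: Tf2O, 2,6-lutidine, CH2Cl2, −78 °C
Reagents that add atoms: triflic anhydride, O=S(=O)(OS(=O)(=O)C(F)(F)F)C(F)(F)F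
Why: Triflation of the primary alcohol gives an alkylating agent reactive enough for enolate alkylation at low temperature.

**Step 6**
Reactants: 7 hydroxy lactone; 9 2-(benzyloxy)ethyl trifluoromethanesulfonate
Product: 11 3-[2-(benzyloxy)ethyl] derivative of 7 (new chain trans to the 4-OH and cis to the 4-CH3), via dilithium alkoxide enolate 10 (not isolated)
Conditions: LiN(i-Pr)2 (2.2 equiv), THF, −78 to −40 °C; then 9, −78 °C; NH4Cl
Reagents that add atoms: none
Why: Fráter–Seebach alkylation: the lactone enolate is alkylated axially on the face anti to the adjacent axial lithium alkoxide, which sets C9 with the side chain trans to the C8 oxygen.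

**Step 7**
Reactants: 11 alkylated hydroxy lactone
Product: 12 open-chain N-methoxy-N-methyl amide: 2-[2-(benzyloxy)ethyl]-3,5-dihydroxy-3,7-dimethyloct-6-enamide (stereocentres as in 11)
Conditions: MeNH(OMe)·HCl, i-PrMgCl, THF, −20 to 0 °C
Reagents that add atoms: N,O-dimethylhydroxylamine hydrochloride, CNOC.Cl
Why: Aminolysis of the lactone by the magnesium amide of N,O-dimethylhydroxylamine (Weinreb amide formation) opens the ring without touching a stereocentre; 12 is used at once to avoid relactonisation.

**Step 8**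
Reactants: 12 dihydroxy Weinreb amide
Product: 13 5-O-tert-butyldimethylsilyl ether of 12
Conditions: TBSCl, imidazole, DMF, 0 °C to rt
Reagents that add atoms: tert-butylchlorodimethylsilane, CC(C)(C)[Si](C)(C)Cl
Why: Selective silylation of the secondary allylic hydroxyl (the tertiary one is inert to TBSCl/imidazole) blocks relactonisation and later lactol formation.

**Step 9**
Reactants: 13 silylated Weinreb amide
Product: 14 2-[2-(benzyloxy)ethyl]-5-(tert-butyldimethylsilyloxy)-3-hydroxy-3,7-dimethyloct-6-enal
Conditions: i-Bu2AlH (2.5 equiv), THF, −78 °C; aq. potassium sodium tartrate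
Reagents that add atoms: none
Why: Hydride reduction of the Weinreb amide stops at the aldehyde because the chelated tetrahedral intermediate survives until work-up.

**Step 10**
Reactants: 14 hydroxy aldehyde
Product: 15 ring B carbinol: cyclohexane with 10α-OH, 5β-isopropenyl, 6α-OTBS, 8α-OH/8β-CH3, 9β-CH2CH2OBn
Conditions: ZnBr2 (1.5 equiv), CH2Cl2, 0 °C
Reagents that add atoms: none
Why: Lewis-acid carbonyl-ene cyclisation (as in citronellal to isopulegol) through a chair with the C6 silyloxy group, the C9 chain and the C8 hydroxyl equatorial should form C5–C10 and place the new isopropenyl group equatorial, so C5 is trans to the C6 oxygen and cis to the C9 chain.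

**Step 11**
Reactants: 15 ring B carbinol
Product: 16 the corresponding C10 ketone (5β-isopropenyl, 6α-OTBS, 8α-OH, 9β-CH2CH2OBn)
Conditions: Dess–Martin periodinane, NaHCO3, CH2Cl2, 0 °C to rt
Reagents that add atoms: none
Why: Buffered Dess–Martin oxidation of the secondary alcohol gives the ketone without conjugating the isopropenyl group and removes the C10 hydroxyl that would otherwise compete with the C6 hydroxyl in the later lactonisation.

**Step 12**
Reactants: 16 isopropenyl ketone
Product: 18 primary alcohol: C5 side chain CH(CH3)CH2OH (C4 epimers), via B-alkyl-9-BBN adduct 17 (not isolated)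
Conditions: 9-BBN, THF, 0 °C to rt; then NaBO3·4H2O, H2O
Reagents that add atoms: sodium perborate, [Na+].[Na+].O[B-]1(O)OO[B-](O)(O)OO1
Why: Chemoselective anti-Markovnikov hydroboration–oxidation: 9-BBN adds to the unhindered 1,1-disubstituted alkene much faster than it reduces the doubly α-branched ketone, and perborate oxidises the borane without epimerising the β-hydroxy ketone.

**Step 13**
Reactants: 18 silyl-protected keto diol
Product: 19 keto triol (C18-OH, 6α-OH, 8α-OH; C10 ketone)
Conditions: HF·pyridine, THF, 0 °C to rt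
Reagents that add atoms: none
Why: Fluoride-mediated desilylation under non-basic conditions frees the C6 hydroxyl without retro-aldol cleavage of the β-hydroxy ketone.

**Step 14**
Reactants: 19 keto triol
Product: 20 keto lactone: trans-fused 18→6α γ-lactone on ring B (C10 ketone, C4 epimers)
Conditions: TEMPO (cat.), PhI(OAc)2 (2.5 equiv), CH2Cl2, rt
Reagents that add atoms: none
Why: Oxidative lactonisation: TEMPO/PhI(OAc)2 oxidises the primary alcohol selectively to the aldehyde, which is trapped by the C6 hydroxyl as a lactol and oxidised on to the γ-lactone; the fusion is trans because the C5–C4 and C6–O bonds are both equatorial.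

**Step 15**
Reactants: 20 keto lactone
Product: 21 methylene lactone (exocyclic C10=CH2)
Conditions: Cp2Ti(μ-Cl)(μ-CH2)AlMe2 (Tebbe reagent), pyridine, THF/toluene, −40 to 0 °C
Reagents that add atoms: Tebbe reagent Cp2Ti(Cl)CH2AlMe2 (chloride drawn terminal on titanium), C[Al](C)C[Ti](Cl)(C1C=CC=C1)C1C=CC=C1
Why: Tebbe methylenation converts the hindered, enolisable ketone into the exocyclic alkene under non-basic conditions and reacts with a ketone faster than with a lactone.

**Step 16**
Reactants: 21 methylene lactone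
Product: 23 hydroxymethyl lactone: C4 bears β-CH3 and CH2OH (future C3) cis to H5, via dilithio lactone enolate 22 (not isolated)
Conditions: LiN(i-Pr)2 (2.3 equiv), THF, −78 °C; then CH2O (gas), −78 to −40 °C; NH4Cl
Reagents that add atoms: formaldehyde, C=O
Why: Aldol-type hydroxymethylation of the lactone enolate: formaldehyde approaches the face anti to C10 on the adjacent ring-fusion carbon C5, so the new CH2OH is cis to H5 and the C4 methyl becomes β.

**Step 17**
Reactants: 23 hydroxymethyl lactone
Product: 24 formyl lactone: C4 bears β-CH3 and the C3 aldehyde; exocyclic C10=CH2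
Conditions: Dess–Martin periodinane, NaHCO3, CH2Cl2, 0 °C
Reagents that add atoms: none
Why: Dess–Martin oxidation of the neopentyl primary alcohol gives the non-enolisable aldehyde and leaves the tertiary alcohol untouched.

**Step 18**
Reactants: 24 formyl lactone; 25 acrolein
Product: 26 tricyclic lactone: trans-decalin (10β-CH3, 5α-H) with 18→6α γ-lactone, 3β-OH, 2-CHO, 8α-OH/8β-CH3, 9β-CH2CH2OBn
Conditions: acrolein (3 equiv), Fe(acac)3 (0.5 equiv), PhSiH3 (2.5 equiv), EtOH/(CH2OH)2 5:1, 0 °C to rt
Reagents that add atoms: none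
Why: Hydrogen-atom transfer from an iron hydride (from Fe(acac)3 and PhSiH3) to the exocyclic C10=CH2 of 24 gives the tertiary C10 radical, which adds to C1 of acrolein (Giese addition, C1–C10 bond); the α-formyl radical is reduced by divalent iron to the iron enolate, whose carbon C2 adds to the neighbouring C3 aldehyde (intramolecular aldol, C2–C3 bond), and the closest known reaction type is the metal-hydride HAT-initiated radical-polar crossover annulation of alkenyl aldehydes with enals. Ring A closes in a 6-(enolexo)-exo-trig aldol mode, a formal [4+2] between the C10–C5–C4–C3 unit and the C1–C2 unit. C10: the acceptor should add to the α face of the planar radical (equatorial attack) because the β face is screened by the axial C8 methyl and by the C4 methyl held in place by the trans-fused lactone, which gives the β methyl and the trans ring fusion. C3: the aldol should pass through a chair in which the iron-bound aldehyde oxygen is equatorial, giving the 3β alcohol, while the C2 formyl centre is transient and is removed in step 20. The step needs H-atom transfer to a single alkene (hence the side chain is carried as a saturated benzyl ether) and radical capture faster than alkene isomerisation, which the unhindered electrophilic acceptor in excess secures; the quaternary C4 rules out enolisation of the aldehyde partner.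

**Step 19**
Reactants: 26 tricyclic hydroxy aldehyde
Product: 27 3β-O-triethylsilyl ether of 26
Conditions: TESCl, imidazole, DMAP (cat.), DMF, rt
Reagents that add atoms: chlorotriethylsilane, CC[Si](CC)(CC)Cl
Why: Silylation of the secondary 3β-alcohol guards against dehydration and retro-aldol during decarbonylation; the tertiary C8 alcohol does not react with TESCl.

**Step 20**
Reactants: 27 silylated aldehyde
Product: 28 decarbonylated lactone (C2 = CH2; 3β-OTES)
Conditions: RhCl(PPh3)3 (1.2 equiv), PhCN, 130 °C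
Reagents that add atoms: none
Why: Tsuji–Wilkinson decarbonylation: oxidative addition of the aldehyde C–H bond, CO extrusion and C–H reductive elimination replace the formyl group by hydrogen.

**Step 21**
Reactants: 28 decalin lactone
Product: 29 triol: C18-OH, 6α-OH, 8α-OH (3β-OTES, C12-OBn)
Conditions: LiAlH4, THF, 0 °C to rt
Reagents that add atoms: none
Why: LiAlH4 reduction of the γ-lactone gives the C18/C6 diol without touching the benzyl ether or any stereocentre; a possible silyl shift between O3 and O18 is harmless because step 22 silylates both.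

**Step 22**
Reactants: 29 triol
Product: 30 tetrakis(triethylsilyl) ether (O3, O18, O6, O8)
Conditions: TESOTf (4 equiv), 2,6-lutidine, CH2Cl2, −78 to 0 °C
Reagents that add atoms: triethylsilyl triflate, CC[Si](CC)(CC)OS(=O)(=O)C(F)(F)F
Why: Triethylsilyl triflate silylates primary, hindered secondary and tertiary hydroxyls alike and gives a uniformly protected core.

**Step 23**
Reactants: 31 but-2-yn-1-ol
Product: 33 (E)-3-iodobut-2-en-1-ol, via alkenylzirconocene 32 (not isolated)
Conditions: Cp2Zr(H)Cl (2.2 equiv), THF, rt; then I2, 0 °C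
Reagents that add atoms: iodine, II
Why: syn-Hydrozirconation places zirconium on the methyl-bearing alkyne carbon (distal to the zirconium alkoxide), and iodinolysis with retention gives the E vinyl iodide.

**Step 24**
Reactants: 33 (E)-3-iodobut-2-en-1-ol
Product: 34 (E)-1-bromo-3-iodobut-2-ene
Conditions: CBr4, PPh3, CH2Cl2, 0 °C
Reagents that add atoms: carbon tetrabromide, BrC(Br)(Br)Br
Why: Appel bromination of the allylic alcohol proceeds without touching the vinyl iodide.

**Step 25**
Reactants: 34 (E)-1-bromo-3-iodobut-2-ene; 35 pentane-2,4-dione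
Product: 37 (E)-6-iodohept-5-en-2-one, via C-alkylated diketone 36 (not isolated)
Conditions: K2CO3, EtOH, reflux
Reagents that add atoms: none
Why: C-alkylation of acetylacetone followed by in situ retro-Claisen deacetylation in ethanolic carbonate should give the methyl ketone.

**Step 26**
Reactants: 37 (E)-6-iodohept-5-en-2-one
Product: 39 (S,E)-3-hydroxy-6-iodohept-5-en-2-one, via aminooxy ketone 38 (not isolated)
Conditions: D-proline (20 mol%), PhN=O, DMSO, rt; then CuSO4·5H2O (30 mol%), MeOH, 0 °C
Reagents that add atoms: nitrosobenzene, O=Nc1ccccc1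
Why: Proline-catalysed α-aminoxylation through the more substituted enamine sets C16, D-proline giving the S centre (mirror image of the R outcome of L-proline); copper-mediated N–O cleavage then frees the hydroxyl.

**Step 27**
Reactants: 39 (S,E)-3-hydroxy-6-iodohept-5-en-2-one; 40 (triphenylphosphoranylidene)ketene
Product: 41 (S)-5-[(E)-3-iodobut-2-enyl]-4-methylfuran-2(5H)-one
Conditions: toluene, 80 °C
Reagents that add atoms: none
Why: The hydroxyl adds to the ketene ylide to give an ester ylide that closes on the ketone by intramolecular Wittig reaction (Bestmann butenolide synthesis) under neutral conditions that preserve C16.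

**Step 28**
Reactants: 30 tetrakis(triethylsilyl) ether
Product: 42 primary C12 alcohol
Conditions: H2 (1 atm), Pd/C (10% palladium on carbon), EtOAc, rt
Reagents that add atoms: none
Why: Hydrogenolysis of the benzyl ether; the triethylsilyl ethers are stable in ethyl acetate and no alkene is present.

**Step 29**
Reactants: 42 primary alcohol
Product: 43 primary C12 iodide
Conditions: I2, PPh3, imidazole, CH2Cl2, 0 °C to rt
Reagents that add atoms: iodine, II
Why: Appel iodination of the only free (primary) hydroxyl.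

**Step 30**
Reactants: 43 primary iodide; 41 (S)-5-[(E)-3-iodobut-2-enyl]-4-methylfuran-2(5H)-one
Product: 45 tetrakis(triethylsilyl) ether of the target, via alkylzinc iodide 44 (not isolated)
Conditions: Zn dust (activated), LiCl, THF, 40 °C; then 41, Pd(PPh3)4 (5 mol%), THF/DMA, rt
Reagents that add atoms: none
Why: Negishi coupling: zinc insertion gives the alkylzinc iodide, which couples with the vinyl iodide under zerovalent-palladium catalysis with retention of the E geometry, and the non-basic organozinc tolerates the butenolide.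

**Step 31**
Reactants: 45 protected target
Product: 46 CNP0307004.1
Conditions: HF·pyridine, THF/pyridine, 0 °C to rt
Reagents that add atoms: none
Why: Global fluoride-mediated desilylation under mildly acidic conditions that leave the butenolide stereocentre and the tertiary alcohol intact.

**Compound list**

1 | methyl 3-methylbut-2-enoate | COC(=O)C=C(C)C | starting material
2 | lithium 1-methoxy-3-methylbuta-1,3-dien-1-olate | [Li]OC(OC)=CC(C)=C | intermediate
3 | 1-methoxy-3-methyl-1-(trimethylsilyloxy)buta-1,3-diene | COC(O[Si](C)(C)C)=CC(C)=C | intermediate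
4 | 3-methylbut-2-enal | CC(C)=CC=O | starting material
5 | (S)-4-methyl-6-(2-methylprop-1-enyl)-5,6-dihydro-2H-pyran-2-one | CC(C)=C[C@@H]1CC(C)=CC(=O)O1 | intermediate
6 | 3,4-epoxide of 5, epoxide oxygen trans to the C6 side chain | CC(C)=C[C@@H]1C[C@@]2(C)O[C@H]2C(=O)O1 | intermediate
7 | 4-hydroxy-4-methyl-6-(2-methylprop-1-enyl)tetrahydropyran-2-one, 4-OH trans to the C6 side chain | CC(C)=C[C@@H]1C[C@@](C)(O)CC(=O)O1 | intermediate
8 | 2-(benzyloxy)ethanol | OCCOCc1ccccc1 | starting material
9 | 2-(benzyloxy)ethyl trifluoromethanesulfonate | O=S(=O)(OCCOCc1ccccc1)C(F)(F)F | intermediate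
10 | dilithium alkoxide enolate of 7 | CC(C)=C[C@@H]1C[C@@](C)(O[Li])C=C(O[Li])O1 | intermediate
11 | 3-[2-(benzyloxy)ethyl]-4-hydroxy-4-methyl-6-(2-methylprop-1-enyl)tetrahydropyran-2-one, side chain trans to 4-OH | CC(C)=C[C@@H]1C[C@@](C)(O)[C@H](CCOCc2ccccc2)C(=O)O1 | intermediate
12 | N-methoxy-N-methyl 2-[2-(benzyloxy)ethyl]-3,5-dihydroxy-3,7-dimethyloct-6-enamide | CON(C)C(=O)[C@@H](CCOCc1ccccc1)[C@](C)(O)C[C@H](O)C=C(C)C | intermediate
13 | 5-O-TBS ether of 12 | CON(C)C(=O)[C@@H](CCOCc1ccccc1)[C@](C)(O)C[C@H](O[Si](C)(C)C(C)(C)C)C=C(C)C | intermediate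
14 | 2-[2-(benzyloxy)ethyl]-5-(tert-butyldimethylsilyloxy)-3-hydroxy-3,7-dimethyloct-6-enal | O=C[C@@H](CCOCc1ccccc1)[C@](C)(O)C[C@H](O[Si](C)(C)C(C)(C)C)C=C(C)C | intermediate
15 | ring B carbinol (10α-OH, 5β-isopropenyl, 6α-OTBS, 8α-OH, 8β-CH3, 9β-CH2CH2OBn) | c1ccccc1COCC[C@@H]1[C@@H](O)[C@H](C(C)=C)[C@@H](O[Si](C)(C)C(C)(C)C)C[C@@]1(C)O | intermediate
16 | ring B C10 ketone with 5β-isopropenyl | c1ccccc1COCC[C@@H]1C(=O)[C@H](C(C)=C)[C@@H](O[Si](C)(C)C(C)(C)C)C[C@@]1(C)O | intermediate
17 | B-alkyl-9-BBN adduct of 16 | c1ccccc1COCC[C@@H]1C(=O)[C@H](C(C)CB2C3CCCC2CCC3)[C@@H](O[Si](C)(C)C(C)(C)C)C[C@@]1(C)O | intermediate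
18 | ring B ketone with C5 side chain CH(CH3)CH2OH, 6α-OTBS | c1ccccc1COCC[C@@H]1C(=O)[C@H](C(C)CO)[C@@H](O[Si](C)(C)C(C)(C)C)C[C@@]1(C)O | intermediate
19 | keto triol (C18-OH, 6α-OH, 8α-OH) | c1ccccc1COCC[C@@H]1C(=O)[C@H](C(C)CO)[C@@H](O)C[C@@]1(C)O | intermediate
20 | keto lactone (trans-fused 18→6α γ-lactone, C10 ketone) | c1ccccc1COCC[C@@H]1C(=O)[C@@H]2C(C)C(=O)O[C@H]2C[C@@]1(C)O | intermediate
21 | methylene lactone (C10=CH2) | c1ccccc1COCC[C@@H]1C(=C)[C@@H]2C(C)C(=O)O[C@H]2C[C@@]1(C)O | intermediate
22 | dilithio lactone enolate of 21 | c1ccccc1COCC[C@@H]1C(=C)[C@@H]2C(C)=C(O[Li])O[C@H]2C[C@@]1(C)O[Li] | intermediate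
23 | hydroxymethyl lactone (C4: β-CH3, CH2OH cis to H5) | c1ccccc1COCC[C@@H]1C(=C)[C@@H]2[C@@](C)(CO)C(=O)O[C@H]2C[C@@]1(C)O | intermediate
24 | formyl lactone (C4: β-CH3, C3 aldehyde; C10=CH2) | c1ccccc1COCC[C@@H]1C(=C)[C@@H]2[C@@](C)(C=O)C(=O)O[C@H]2C[C@@]1(C)O | intermediate
25 | acrolein | C=CC=O | starting material
26 | tricyclic lactone: 2-formyl-3β-hydroxy trans-decalin with 18→6α lactone, 8α-OH, 9β-CH2CH2OBn | c1ccccc1COCC[C@@H]1[C@@]2(C)CC(C=O)[C@H](O)[C@@]3(C)C(=O)O[C@H]([C@H]23)C[C@@]1(C)O | intermediate
27 | 3β-O-TES ether of 26 | c1ccccc1COCC[C@@H]1[C@@]2(C)CC(C=O)[C@H](O[Si](CC)(CC)CC)[C@@]3(C)C(=O)O[C@H]([C@H]23)C[C@@]1(C)O | intermediate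
28 | decarbonylated lactone (3β-OTES, 18→6α lactone) | c1ccccc1COCC[C@@H]1[C@@]2(C)CC[C@H](O[Si](CC)(CC)CC)[C@@]3(C)C(=O)O[C@H]([C@H]23)C[C@@]1(C)O | intermediate
29 | decalin triol (C18-OH, 6α-OH, 8α-OH; 3β-OTES; C12-OBn) | c1ccccc1COCC[C@@H]1[C@@]2(C)CC[C@H](O[Si](CC)(CC)CC)[C@@](C)(CO)[C@@H]2[C@@H](O)C[C@@]1(C)O | intermediate
30 | decalin tetrakis(triethylsilyl) ether with C12-OBn | c1ccccc1COCC[C@@H]1[C@@]2(C)CC[C@H](O[Si](CC)(CC)CC)[C@@](C)(CO[Si](CC)(CC)CC)[C@@H]2[C@@H](O[Si](CC)(CC)CC)C[C@@]1(C)O[Si](CC)(CC)CC | intermediate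
31 | but-2-yn-1-ol | CC#CCO | starting material
32 | O-zirconated (E)-alkenylzirconocene chloride from 31 | C/C(=C\CO[Zr](Cl)(C1C=CC=C1)C1C=CC=C1)[Zr](Cl)(C1C=CC=C1)C1C=CC=C1 | intermediate
33 | (E)-3-iodobut-2-en-1-ol | C/C(I)=C\CO | intermediate
34 | (E)-1-bromo-3-iodobut-2-ene | C/C(I)=C\CBr | intermediate
35 | pentane-2,4-dione | CC(=O)CC(C)=O | starting material
36 | 3-[(E)-3-iodobut-2-enyl]pentane-2,4-dione | C/C(I)=C\CC(C(C)=O)C(C)=O | intermediate
37 | (E)-6-iodohept-5-en-2-one | C/C(I)=C\CCC(C)=O | intermediate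
38 | (S,E)-6-iodo-3-(phenylaminooxy)hept-5-en-2-one | C/C(I)=C\C[C@H](ONc1ccccc1)C(C)=O | intermediate
39 | (S,E)-3-hydroxy-6-iodohept-5-en-2-one | C/C(I)=C\C[C@H](O)C(C)=O | intermediate
40 | (triphenylphosphoranylidene)ketene | O=C=C=P(c1ccccc1)(c1ccccc1)c1ccccc1 | starting material
41 | (S)-5-[(E)-3-iodobut-2-enyl]-4-methylfuran-2(5H)-one | CC1=CC(=O)O[C@H]1C/C=C(\C)I | intermediate
42 | decalin tetrakis(triethylsilyl) ether, C12 alcohol | OCC[C@@H]1[C@@]2(C)CC[C@H](O[Si](CC)(CC)CC)[C@@](C)(CO[Si](CC)(CC)CC)[C@@H]2[C@@H](O[Si](CC)(CC)CC)C[C@@]1(C)O[Si](CC)(CC)CC | intermediate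
43 | decalin tetrakis(triethylsilyl) ether, C12 iodide | ICC[C@@H]1[C@@]2(C)CC[C@H](O[Si](CC)(CC)CC)[C@@](C)(CO[Si](CC)(CC)CC)[C@@H]2[C@@H](O[Si](CC)(CC)CC)C[C@@]1(C)O[Si](CC)(CC)CC | intermediate
44 | alkylzinc iodide from 43 | I[Zn]CC[C@@H]1[C@@]2(C)CC[C@H](O[Si](CC)(CC)CC)[C@@](C)(CO[Si](CC)(CC)CC)[C@@H]2[C@@H](O[Si](CC)(CC)CC)C[C@@]1(C)O[Si](CC)(CC)CC | intermediate
45 | tetrakis(triethylsilyl) ether of the target | CC1=CC(=O)O[C@H]1C/C=C(\C)CC[C@@H]1[C@@]2(C)CC[C@H](O[Si](CC)(CC)CC)[C@@](C)(CO[Si](CC)(CC)CC)[C@@H]2[C@@H](O[Si](CC)(CC)CC)C[C@@]1(C)O[Si](CC)(CC)CC | intermediate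
46 | CNP0307004.1 | CC1=CC(=O)O[C@H]1C/C=C(\C)CC[C@@H]1[C@@]2(C)CC[C@H](O)[C@@](C)(CO)[C@@H]2[C@@H](O)C[C@@]1(C)O | target

**Step count**

Total step count: 31. Longest linear sequence: 25 (steps 1–4, 6–22, 28–31); steps 5 and 23–27 are branches.

**Steps most likely to fail**

Step 18. The iron enolate may be protonated by the alcoholic medium before it closes onto the hindered neopentyl aldehyde, may close on the wrong aldehyde face, or the C10 radical may revert to an isomerised alkene. The fallback sets out from 24 and separates the two bond formations. The same Fe(acac)3/PhSiH3 conditions with phenyl vinyl sulfone as acceptor give the open sulfone aldehyde F1 (C1–C10 bond only). LiN(SiMe3)2 in THF then generates the α-sulfonyl carbanion, which adds reversibly to the C3 aldehyde and should settle in the equatorial β-hydroxy sulfone F2. Sodium amalgam (Na2HPO4, MeOH) removes the sulfonyl group to give the 3β-alcohol F3, and TESCl/imidazole returns to the route at 28.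

Step 10. The Lewis acid may ionise the allylic silyl ether, or the inductively deactivated alkene may react too slowly, giving poor conversion or poor control at C5. The fallback sets out from 14 and replaces the carbonyl-ene closure by a transition-metal enyne cycloisomerisation that forms the exocyclic methylene directly. Ohira–Bestmann homologation (dimethyl 1-diazo-2-oxopropylphosphonate, K2CO3, MeOH) gives enyne F4. Pd(OAc)2/PPh3 in benzene at 60 °C (Alder-ene cycloisomerisation) closes C5–C10 to diene F5 (C10=CH2, 5β-isopropenyl). 9-BBN then NaBO3 hydroborates the less hindered isopropenyl group to alcohol F6, HF·pyridine gives diol F7, and TEMPO/PhI(OAc)2 lactonises it, returning to the route at 21.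

Step 20. Decarbonylation at the hindered secondary centre may stall, or elimination of the β-silyloxy group may compete at 130 °C. The fallback sets out from 27 and removes the carbon oxidatively and then by a radical chain. Pinnick oxidation (NaClO2, NaH2PO4, 2-methyl-2-butene) gives acid F8. N-Hydroxypyridine-2-thione with DCC/DMAP gives the Barton ester F9, and photolysis with t-BuSH (Barton reductive decarboxylation) returns to the route at 28.

**Further compounds**

F1 | step 18 | open sulfone aldehyde: 24 with C10 bearing β-CH3 and CH2CH2SO2Ph | c1ccccc1COCC[C@@H]1[C@@](C)(CCS(=O)(=O)c3ccccc3)[C@@H]2[C@@](C)(C=O)C(=O)O[C@H]2C[C@@]1(C)O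
F2 | step 18 | tricyclic β-hydroxy sulfone (2-SO2Ph, 3β-OH) | c1ccccc1COCC[C@@H]1[C@@]2(C)CC(S(=O)(=O)c4ccccc4)[C@H](O)[C@@]3(C)C(=O)O[C@H]([C@H]23)C[C@@]1(C)O
F3 | step 18 | tricyclic 3β-alcohol (desilyl 28) | c1ccccc1COCC[C@@H]1[C@@]2(C)CC[C@H](O)[C@@]3(C)C(=O)O[C@H]([C@H]23)C[C@@]1(C)O
F4 | step 10 | enyne: 3-[2-(benzyloxy)ethyl]-6-(tert-butyldimethylsilyloxy)-4,8-dimethylnon-7-en-1-yn-4-ol | C#C[C@@H](CCOCc1ccccc1)[C@](C)(O)C[C@H](O[Si](C)(C)C(C)(C)C)C=C(C)C
F5 | step 10 | ring B diene (C10=CH2, 5β-isopropenyl, 6α-OTBS) | c1ccccc1COCC[C@@H]1C(=C)[C@H](C(C)=C)[C@@H](O[Si](C)(C)C(C)(C)C)C[C@@]1(C)O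
F6 | step 10 | ring B alcohol (C10=CH2, C5 side chain CH(CH3)CH2OH, 6α-OTBS) | c1ccccc1COCC[C@@H]1C(=C)[C@H](C(C)CO)[C@@H](O[Si](C)(C)C(C)(C)C)C[C@@]1(C)O
F7 | step 10 | ring B diol (C10=CH2, C18-OH, 6α-OH) | c1ccccc1COCC[C@@H]1C(=C)[C@H](C(C)CO)[C@@H](O)C[C@@]1(C)O
F8 | step 20 | tricyclic 2-carboxylic acid (3β-OTES) | c1ccccc1COCC[C@@H]1[C@@]2(C)CC(C(=O)O)[C@H](O[Si](CC)(CC)CC)[C@@]3(C)C(=O)O[C@H]([C@H]23)C[C@@]1(C)O
F9 | step 20 | Barton ester of F8 | c1ccccc1COCC[C@@H]1[C@@]2(C)CC(C(=O)On4ccccc4=S)[C@H](O[Si](CC)(CC)CC)[C@@]3(C)C(=O)O[C@H]([C@H]23)C[C@@]1(C)O
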